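**Retrosynthetic overview**

1. Numbering: ten-membered ring C1–C10 (C1=C10 E, methyl C14 on C10, OAc on C2, OH and methyl C15 on C4, methacrylate on C6), fused butenolide O–C8(=C9)–C7=C11(C13H2OH)–C12(=O). The strategy rests on C4 lying between two CH2 groups (C3, C5), each leading to an oxygen-bearing stereocentre (C2, C6): the imprint of one dithiane carbon that has opened two terminal epoxides.
2. Last disconnections: the three ester/silyl groups, then the ten-membered ring at C8=C9 (intramolecular vinylogous aldol condensation of the butenolide C8H2 with a C9 enal; C1=C10 from a Wittig reaction).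
3. Butenolide built on C7: aldehyde → β-keto ester (C7–C11) → (Z)-enol triflate → hydroxymethylation (C7–C8) and lactonisation.
4. C4 carbinol: ketone → methylene → hydroxyl-directed epoxidation → hydride opening.
5. C3–C4 and C4–C5: one-flask union of a 2-silyl-1,3-dithiane with two glycidyl ethers, relayed by a 1,4-Brook rearrangement. Ring order: butenolide (step 15), then the ten-membered carbocycle (step 19).

Key step: step 3

Remark: C1 carries the 4-methoxybenzyl and C7 the benzyl ether so that C7 is unmasked first (Raney Ni) and C1 later (DDQ) beside the butenolide; compounds 4, 6, 18, 25 and 30 are taken as commercial, and the SMILES strings are authoritative for configuration.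

**Route**

Step 1
Reactants: 1 1,3-dithiane
Product: 3 2-(tert-butyldimethylsilyl)-1,3-dithiane, via 2-lithio-1,3-dithiane 2 (not isolated)
Conditions: n-BuLi, THF, −30 °C; then t-BuMe2SiCl, −78 °C → rt
Reagents that add atoms: tert-butyldimethylsilyl chloride, CC(C)(C)[Si](C)(C)Cl
Why: Corey–Seebach metalation at C2 of the dithiane followed by C-silylation of the carbanion is the standard preparation of the silyl linchpin; no stereocentre is involved.

Step 2
Reactants: 4 (R)-glycidol
Product: 5 (S)-4-methoxybenzyl glycidyl ether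
Conditions: NaH, 4-MeOC6H4CH2Cl, Bu4NI (cat.), DMF, 0 °C → rt
Reagents that add atoms: 4-methoxybenzyl chloride, COc1ccc(CCl)cc1
Why: Williamson etherification of the primary alkoxide leaves the oxirane carbon untouched, so the stereocentre of 4 is retained (the descriptor changes from R to S only through the change in CIP priorities) and a Payne shift would be degenerate.

Step 3
Reactants: 3 2-(tert-butyldimethylsilyl)-1,3-dithiane; 5 (S)-4-methoxybenzyl glycidyl ether; 6 (R)-benzyl glycidyl ether
Product: 10 2-[(2R)-3-benzyloxy-2-hydroxypropyl]-2-[(2S)-2-(tert-butyldimethylsilyloxy)-3-(4-methoxybenzyloxy)propyl]-1,3-dithiane (C1–C7 chain; C4 = dithiane carbon; O2 silylated; O6 free), via lithiated silyl dithiane 7 (not isolated), via lithium alkoxide of the first opening 8 (not isolated), via Brook-rearranged dithiane anion 9 (not isolated)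
Conditions: t-BuLi, Et2O, −78 → −45 °C; then 5, Et2O, −78 → −25 °C; then 6, HMPA, Et2O, −78 °C → rt; aq. NH4Cl
Reagents that add atoms: none
Why: t-BuLi deprotonates 3 to carbanion 7, which opens epoxide 5 by SN2 attack at its terminal CH2 (C3–C4 bond) to give alkoxide 8, stable in ether; HMPA added with epoxide 6 triggers the 1,4-Brook shift of silicon from C4 to O2, unmasking carbanion 9, which opens 6 at its terminal CH2 (C4–C5 bond). The closest known reaction type is the solvent-controlled three-component coupling of a 2-silyl-1,3-dithiane with two different epoxides (anion relay). No ring is closed. No stereocentre is created: C2 and C6 are the epoxide methine carbons, untouched because both openings occur at CH2, so they carry over the configurations of 5 and 6. The step needs each epoxide to react once and only at its terminal carbon; the first is secured by withholding the polar cosolvent until 5 is consumed, the second by the unhindered monosubstituted oxiranes. The relay also leaves O2 silylated and O6 free, the differentiation used in steps 6, 20 and 22.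

Step 4
Reactants: 10 C1–C7 dithiane
Product: 11 (2S,6R)-7-benzyloxy-6-hydroxy-1-(4-methoxybenzyloxy)-2-(tert-butyldimethylsilyloxy)heptan-4-one
Conditions: MeI, CaCO3, MeCN/H2O (9:1), 45 °C
Reagents that add atoms: water, O
Why: S-alkylative dithioketal hydrolysis (methylation makes sulfur a leaving group and water captures the thionium ion) releases the ketone under CaCO3-buffered conditions that spare the silyl, benzyl and 4-methoxybenzyl ethers and do not dehydrate the β-hydroxy ketone.

Step 5
Reactants: 11 β-hydroxy ketone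
Product: 12 (2S,6R)-7-benzyloxy-1-(4-methoxybenzyloxy)-4-methylidene-2-(tert-butyldimethylsilyloxy)heptan-6-ol
Conditions: Zn, CH2Br2, TiCl4, THF/CH2Cl2, 0 °C → rt
Reagents that add atoms: dibromomethane, BrCBr
Why: Takai–Lombardo methylenation with the non-basic zinc/titanium methylene reagent converts the ketone into the 1,1-disubstituted alkene without the retro-aldol cleavage or β-elimination that a basic ylide would risk with a β-hydroxy/β-silyloxy ketone.

Step 6
Reactants: 12 homoallylic alcohol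
Product: 13 C4 spiro-oxirane of 12 (2S,6R; oxirane oxygen on C4 anti to the C6 hydroxyl and the C2 silyloxy group)
Conditions: VO(acac)2 (5 mol %), t-BuOOH, CH2Cl2, 0 °C → rt
Reagents that add atoms: tert-butyl hydroperoxide, CC(C)(C)OO
Why: Hydroxyl-directed vanadium-catalysed epoxidation of a homoallylic alcohol: the vanadate ester of the C6 hydroxyl should deliver oxygen through a chair-like transition state with the C7 substituent equatorial and the metal over the unsubstituted CH2 terminus of the alkene, which places the new C4–O bond anti to O6 (and so anti to the syn-related O2) and sets C4.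

Step 7
Reactants: 13 epoxy alcohol
Product: 14 (2S,6R)-7-benzyloxy-1-(4-methoxybenzyloxy)-4-methyl-2-(tert-butyldimethylsilyloxy)heptane-4,6-diol (C4 hydroxyl anti to O2 and O6)
Conditions: LiAlH4, THF, 0 °C → rt; aq. NaOH work-up
Reagents that add atoms: none
Why: Hydride opens the 2,2-disubstituted oxirane by SN2 attack at its unhindered CH2 carbon, which becomes methyl C15, while the C4–O bond and therefore the C4 configuration stay untouched.

Step 8
Reactants: 14 diol
Product: 15 4,6-bis(triethylsilyl) ether of 14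
Conditions: Et3SiOTf, 2,6-lutidine, CH2Cl2, −78 → 0 °C
Reagents that add atoms: triethylsilyl trifluoromethanesulfonate, CC[Si](CC)(CC)OS(=O)(=O)C(F)(F)F
Why: Silyl triflate silylation caps the secondary C6 and the tertiary C4 hydroxyl (which would otherwise form five-membered lactols with the C7 and C1 aldehydes to come) as triethylsilyl ethers that can later be removed beside the TBS ether.

Step 9
Reactants: 15 bis(triethylsilyl) ether
Product: 16 C7 primary alcohol (7-O-debenzylated 15)
Conditions: H2 (1 atm), Raney Ni (W-2 grade, washed neutral), EtOH, rt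
Reagents that add atoms: none
Why: Hydrogenolysis over Raney Ni cleaves the benzyl ether selectively, the 4-methoxybenzyl ether and the silyl ethers being inert to this catalyst, so that C7 is unmasked first.

Step 10
Reactants: 16 C7 alcohol
Product: 17 C7 aldehyde (2S,6R; 6-O-TES, 4-O-TES, 2-O-TBS, 1-O-PMB)
Conditions: Dess–Martin periodinane, pyridine, CH2Cl2, 0 °C → rt
Reagents that add atoms: none
Why: Buffered Dess–Martin oxidation gives the α-silyloxy aldehyde without epimerising C6 or shifting the neighbouring silyl group.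

Step 11
Reactants: 18 ethyl 3-hydroxypropanoate
Product: 19 ethyl 3-(tert-butyldiphenylsilyloxy)propanoate
Conditions: t-BuPh2SiCl, imidazole, DMF, rt
Reagents that add atoms: tert-butyl(chloro)diphenylsilane, CC(C)(C)[Si](Cl)(c1ccccc1)c2ccccc2
Why: Imidazole-mediated silylation of the primary alcohol supplies the C11–C13 donor with O13 carrying the silyl group meant to last until the final step.

Step 12
Reactants: 17 C7 aldehyde; 19 ethyl 3-(tert-butyldiphenylsilyloxy)propanoate
Product: 21 β-hydroxy ester (C7 carbinol; C11 bearing CH2OTBDPS and CO2Et; mixture at C7 and C11), via lithium ester enolate 20 (not isolated)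
Conditions: LiN(iPr)2, THF, −78 °C (19, 20 min); then 17, −78 °C; aq. NH4Cl at −78 °C
Reagents that add atoms: none
Why: Ester enolate aldol addition forms the C7–C11 bond at −78 °C, where β-elimination of silanolate from the enolate and 1,2-silyl migration in the aldolate are slow; the C7 and C11 centres form unselectively and are both erased in steps 13 and 14.

Step 13
Reactants: 21 β-hydroxy ester
Product: 22 β-keto ester (C7 ketone; C11 epimers and enol)
Conditions: Dess–Martin periodinane, pyridine, CH2Cl2, rt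
Reagents that add atoms: none
Why: Dess–Martin oxidation of the secondary C7 carbinol gives the β-keto ester, removing the C7 stereocentre and making C11 enolisable.

Step 14
Reactants: 22 β-keto ester
Product: 24 (Z)-enol triflate (C7–OTf cis to the C12 ester; C6 cis to C13), via chelated sodium enolate 23 (not isolated)
Conditions: NaH, THF, 0 °C; then PhNTf2, 0 °C → rt
Reagents that add atoms: N-phenylbis(trifluoromethanesulfonimide), O=S(=O)(N(c1ccccc1)S(=O)(=O)C(F)(F)F)C(F)(F)F
Why: O-sulfonylation of the sodium-chelated enolate, in which the enolate oxygen and the ester carbonyl are held cis, gives the (Z)-enol triflate needed for lactonisation, the more acidic C11–H being removed in preference to C6–H.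

Step 15
Reactants: 24 (Z)-enol triflate; 25 (tributylstannyl)methanol
Product: 27 butenolide: 4-substituted 3-(tert-butyldiphenylsilyloxymethyl)furan-2(5H)-one with C8H2 (2S,6R; 1-O-PMB), via hydroxymethyl enoate 26 (not isolated)
Conditions: Pd(PPh3)4 (5 mol %), LiCl, 1,4-dioxane, 90 °C
Reagents that add atoms: none
Why: Migita–Kosugi–Stille coupling transfers the hydroxymethyl group to C7 with retention of alkene geometry, and the resulting cis γ-hydroxy enoate lactonises in the flask (5-exo-trig acyl substitution) to close the butenolide ring.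

Step 16
Reactants: 27 butenolide
Product: 28 C1 primary alcohol (1-O-PMB removed)
Conditions: DDQ, CH2Cl2/pH 7 buffer (10:1), 0 °C → rt
Reagents that add atoms: none
Why: Oxidative cleavage of the 4-methoxybenzyl ether (hydride abstraction, then hydrolysis of the oxocarbenium ion) frees the C1 hydroxyl without touching the silyl ethers or the butenolide.

Step 17
Reactants: 28 C1 alcohol
Product: 29 C1 aldehyde
Conditions: Dess–Martin periodinane, pyridine, CH2Cl2, 0 °C → rt
Reagents that add atoms: none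
Why: Dess–Martin oxidation gives the α-silyloxy aldehyde under neutral conditions that do not enolise the butenolide or epimerise C2.

Step 18
Reactants: 29 C1 aldehyde; 30 2-(triphenylphosphoranylidene)propanal
Product: 31 (E)-enal butenolide (C1=C10 E; C9 aldehyde; C8H2 butenolide)
Conditions: toluene, 80 °C
Reagents that add atoms: none
Why: Wittig olefination with the stabilised α-methyl ylide gives the (E)-2-methyl enal, and the neutral ylide is too weak a base to deprotonate the butenolide.

Step 19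
Reactants: 31 (E)-enal butenolide
Product: 34 macrocyclic γ-ylidenebutenolide (2-O-TBS, 4,6-bis-O-TES, 13-O-TBDPS; C1=C10 E; C8=C9 with C10 cis to C7), via 2-silyloxyfuran 32 (not isolated), via macrocyclic aldol silyl ether 33 (not isolated)
Conditions: t-BuMe2SiOTf, iPr2NEt, CH2Cl2 (0.5 mM, 31 added by syringe pump), −78 → 0 °C; then DBU, 0 °C → rt
Reagents that add atoms: none
Why: Proposed new method: soft enolisation turns the butenolide into 2-silyloxyfuran 32, whose C8 (the only unsubstituted nucleophilic furan position) should add to the silyl-triflate-activated C9 aldehyde in an intramolecular vinylogous Mukaiyama aldol reaction that closes the ten-membered ring under high dilution, after which DBU removes the acidic C8–H and expels the C9 silyloxy group (E1cB) so that the ring itself dictates the C8=C9 geometry; the closest known reaction type is the intermolecular one-flask silyloxyfuran aldol/β-elimination route to γ-ylidenebutenolides.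

Step 20
Reactants: 34 macrocyclic γ-ylidenebutenolide
Product: 35 4,6-diol (2-O-TBS, 13-O-TBDPS)
Conditions: PPTS, MeOH/CH2Cl2, 0 °C → rt
Reagents that add atoms: none
Why: Acid-catalysed methanolysis removes the two triethylsilyl ethers much faster than the secondary TBS and primary TBDPS ethers, unveiling the C6 and C4 hydroxyls.

Step 21
Reactants: 35 4,6-diol
Product: 36 6-methacrylate (C4 hydroxyl free)
Conditions: (CH2=C(CH3)CO)2O, Et3N, DMAP (cat.), CH2Cl2, 0 °C → rt
Reagents that add atoms: methacrylic anhydride, CC(=C)C(=O)OC(=O)C(C)=C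
Why: DMAP-catalysed acylation esterifies the secondary C6 hydroxyl, the tertiary C4 hydroxyl being too hindered to react under these conditions.

Step 22
Reactants: 36 6-methacrylate
Product: 37 C2 alcohol (13-O-TBDPS retained)
Conditions: HF·pyridine, pyridine, THF, 0 °C → rt
Reagents that add atoms: none
Why: Buffered hydrogen fluoride cleaves the secondary allylic TBS ether at C2 while the bulkier, more acid-stable primary TBDPS ether and both ester functions persist.

Step 23
Reactants: 37 C2 alcohol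
Product: 38 2-acetate 6-methacrylate 13-O-TBDPS ether
Conditions: Ac2O, pyridine, DMAP (cat.), CH2Cl2, 0 °C
Reagents that add atoms: acetic anhydride, CC(=O)OC(C)=O
Why: Acetylation takes place at the only unhindered free hydroxyl (secondary allylic C2), the tertiary C4 hydroxyl staying free and O13 still being silylated.

Step 24
Reactants: 38 silyl ether of the target
Product: 39 target, (2S,4S,6R)-2-acetoxy-4,13-dihydroxy-6-methacryloyloxygermacra-1(10)E,7(11),8-trien-12,8-olide
Conditions: Bu4NF, AcOH (1:1), THF, 0 °C → rt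
Reagents that add atoms: none
Why: Acetic acid-buffered fluoride cleaves the primary TBDPS ether without acyl migration, ester cleavage or opening of the enol lactone, releasing the target.

**Compound list**

1 | 1,3-dithiane | C1CSCSC1 | starting material
2 | 2-lithio-1,3-dithiane (not isolated) | [Li]C1SCCCS1 | intermediate
3 | 2-(tert-butyldimethylsilyl)-1,3-dithiane | CC(C)(C)[Si](C)(C)C1SCCCS1 | intermediate
4 | (R)-glycidol | OC[C@@H]1CO1 | starting material
5 | (S)-4-methoxybenzyl glycidyl ether | C1O[C@@H]1COCc2ccc(OC)cc2 | intermediate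
6 | (R)-benzyl glycidyl ether | C1O[C@H]1COCc2ccccc2 | starting material
7 | 2-lithio-2-(tert-butyldimethylsilyl)-1,3-dithiane (not isolated) | [Li]C1(SCCCS1)[Si](C)(C)C(C)(C)C | intermediate
8 | lithium (2S)-1-(4-methoxybenzyloxy)-3-[2-(tert-butyldimethylsilyl)-1,3-dithian-2-yl]propan-2-olate (not isolated) | [Li]O[C@H](COCc1ccc(OC)cc1)CC2(SCCCS2)[Si](C)(C)C(C)(C)C | intermediate
9 | 2-lithio-2-[(2S)-2-(tert-butyldimethylsilyloxy)-3-(4-methoxybenzyloxy)propyl]-1,3-dithiane (not isolated) | [Li]C1(SCCCS1)C[C@H](O[Si](C)(C)C(C)(C)C)COCc2ccc(OC)cc2 | intermediate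
10 | 2-[(2R)-3-benzyloxy-2-hydroxypropyl]-2-[(2S)-2-(tert-butyldimethylsilyloxy)-3-(4-methoxybenzyloxy)propyl]-1,3-dithiane | O[C@@H](COCc1ccccc1)CC2(SCCCS2)C[C@H](O[Si](C)(C)C(C)(C)C)COCc3ccc(OC)cc3 | intermediate
11 | (2S,6R)-7-benzyloxy-6-hydroxy-1-(4-methoxybenzyloxy)-2-(tert-butyldimethylsilyloxy)heptan-4-one | O[C@@H](COCc1ccccc1)CC(=O)C[C@H](O[Si](C)(C)C(C)(C)C)COCc2ccc(OC)cc2 | intermediate
12 | (2S,6R)-7-benzyloxy-1-(4-methoxybenzyloxy)-4-methylidene-2-(tert-butyldimethylsilyloxy)heptan-6-ol | O[C@@H](COCc1ccccc1)CC(=C)C[C@H](O[Si](C)(C)C(C)(C)C)COCc2ccc(OC)cc2 | intermediate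
13 | C4 spiro-oxirane of 12 (oxirane oxygen anti to O2 and O6) | O[C@@H](COCc1ccccc1)C[C@@]2(OC2)C[C@H](O[Si](C)(C)C(C)(C)C)COCc3ccc(OC)cc3 | intermediate
14 | (2S,6R)-7-benzyloxy-1-(4-methoxybenzyloxy)-4-methyl-2-(tert-butyldimethylsilyloxy)heptane-4,6-diol (C4 hydroxyl anti to O2 and O6) | O[C@@H](COCc1ccccc1)C[C@@](C)(O)C[C@H](O[Si](C)(C)C(C)(C)C)COCc2ccc(OC)cc2 | intermediate
15 | 4,6-bis(triethylsilyl) ether of 14 | CC[Si](CC)(CC)O[C@@H](COCc1ccccc1)C[C@@](C)(O[Si](CC)(CC)CC)C[C@H](O[Si](C)(C)C(C)(C)C)COCc2ccc(OC)cc2 | intermediate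
16 | C7 primary alcohol (7-O-debenzylated 15) | CC[Si](CC)(CC)O[C@@H](CO)C[C@@](C)(O[Si](CC)(CC)CC)C[C@H](O[Si](C)(C)C(C)(C)C)COCc1ccc(OC)cc1 | intermediate
17 | C7 aldehyde | CC[Si](CC)(CC)O[C@@H](C=O)C[C@@](C)(O[Si](CC)(CC)CC)C[C@H](O[Si](C)(C)C(C)(C)C)COCc1ccc(OC)cc1 | intermediate
18 | ethyl 3-hydroxypropanoate | CCOC(=O)CCO | starting material
19 | ethyl 3-(tert-butyldiphenylsilyloxy)propanoate | CCOC(=O)CCO[Si](c1ccccc1)(c2ccccc2)C(C)(C)C | intermediate
20 | lithium enolate of 19 (not isolated) | CCOC(O[Li])=CCO[Si](c1ccccc1)(c2ccccc2)C(C)(C)C | intermediate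
21 | β-hydroxy ester (C7 carbinol, C11 bearing CH2OTBDPS and CO2Et; mixture at C7 and C11) | CC[Si](CC)(CC)O[C@@H](C(O)C(CO[Si](c1ccccc1)(c2ccccc2)C(C)(C)C)C(=O)OCC)C[C@@](C)(O[Si](CC)(CC)CC)C[C@H](O[Si](C)(C)C(C)(C)C)COCc3ccc(OC)cc3 | intermediate
22 | β-keto ester (C7 ketone) | CC[Si](CC)(CC)O[C@@H](C(=O)C(CO[Si](c1ccccc1)(c2ccccc2)C(C)(C)C)C(=O)OCC)C[C@@](C)(O[Si](CC)(CC)CC)C[C@H](O[Si](C)(C)C(C)(C)C)COCc3ccc(OC)cc3 | intermediate
23 | chelated sodium (Z)-enolate of 22 (not isolated) | CC[Si](CC)(CC)O[C@@H](/C(O[Na])=C(\CO[Si](c1ccccc1)(c2ccccc2)C(C)(C)C)C(=O)OCC)C[C@@](C)(O[Si](CC)(CC)CC)C[C@H](O[Si](C)(C)C(C)(C)C)COCc3ccc(OC)cc3 | intermediate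
24 | (Z)-enol triflate (C7–OTf cis to the C12 ester) | CC[Si](CC)(CC)O[C@@H](/C(OS(=O)(=O)C(F)(F)F)=C(\CO[Si](c1ccccc1)(c2ccccc2)C(C)(C)C)C(=O)OCC)C[C@@](C)(O[Si](CC)(CC)CC)C[C@H](O[Si](C)(C)C(C)(C)C)COCc3ccc(OC)cc3 | intermediate
25 | (tributylstannyl)methanol | OC[Sn](CCCC)(CCCC)CCCC | starting material
26 | (E)-hydroxymethyl enoate (C8H2OH cis to the ester; not isolated) | CC[Si](CC)(CC)O[C@@H](/C(CO)=C(\CO[Si](c1ccccc1)(c2ccccc2)C(C)(C)C)C(=O)OCC)C[C@@](C)(O[Si](CC)(CC)CC)C[C@H](O[Si](C)(C)C(C)(C)C)COCc3ccc(OC)cc3 | intermediate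
27 | butenolide with C8H2 (1-O-PMB) | CC[Si](CC)(CC)O[C@@H](C1=C(CO[Si](c2ccccc2)(c3ccccc3)C(C)(C)C)C(=O)OC1)C[C@@](C)(O[Si](CC)(CC)CC)C[C@H](O[Si](C)(C)C(C)(C)C)COCc4ccc(OC)cc4 | intermediate
28 | C1 primary alcohol | CC[Si](CC)(CC)O[C@@H](C1=C(CO[Si](c2ccccc2)(c3ccccc3)C(C)(C)C)C(=O)OC1)C[C@@](C)(O[Si](CC)(CC)CC)C[C@H](O[Si](C)(C)C(C)(C)C)CO | intermediate
29 | C1 aldehyde | CC[Si](CC)(CC)O[C@@H](C1=C(CO[Si](c2ccccc2)(c3ccccc3)C(C)(C)C)C(=O)OC1)C[C@@](C)(O[Si](CC)(CC)CC)C[C@H](O[Si](C)(C)C(C)(C)C)C=O | intermediate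
30 | 2-(triphenylphosphoranylidene)propanal | CC(C=O)=P(c1ccccc1)(c2ccccc2)c3ccccc3 | starting material
31 | (E)-enal butenolide (seco precursor) | CC[Si](CC)(CC)O[C@@H](C1=C(CO[Si](c2ccccc2)(c3ccccc3)C(C)(C)C)C(=O)OC1)C[C@@](C)(O[Si](CC)(CC)CC)C[C@H](O[Si](C)(C)C(C)(C)C)/C=C(C)/C=O | intermediate
32 | 2-(tert-butyldimethylsilyloxy)furan of 31 (not isolated) | CC[Si](CC)(CC)O[C@@H](c1coc(O[Si](C)(C)C(C)(C)C)c1CO[Si](c2ccccc2)(c3ccccc3)C(C)(C)C)C[C@@](C)(O[Si](CC)(CC)CC)C[C@H](O[Si](C)(C)C(C)(C)C)/C=C(C)/C=O | intermediate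
33 | macrocyclic aldol silyl ether (C8–H, C9–OTBS; mixture at C8 and C9; not isolated) | CC[Si](CC)(CC)O[C@@H]1C[C@@](C)(O[Si](CC)(CC)CC)C[C@H](O[Si](C)(C)C(C)(C)C)/C=C(C)/C(O[Si](C)(C)C(C)(C)C)C2OC(=O)C(CO[Si](c3ccccc3)(c4ccccc4)C(C)(C)C)=C21 | intermediate
34 | macrocyclic γ-ylidenebutenolide (2-O-TBS, 4,6-bis-O-TES, 13-O-TBDPS) | CC[Si](CC)(CC)O[C@@H]1C[C@@](C)(O[Si](CC)(CC)CC)C[C@H](O[Si](C)(C)C(C)(C)C)/C=C(C)/C=C2/OC(=O)C(CO[Si](c3ccccc3)(c4ccccc4)C(C)(C)C)=C21 | intermediate
35 | 4,6-diol (2-O-TBS, 13-O-TBDPS) | O[C@@H]1C[C@@](C)(O)C[C@H](O[Si](C)(C)C(C)(C)C)/C=C(C)/C=C2/OC(=O)C(CO[Si](c3ccccc3)(c4ccccc4)C(C)(C)C)=C21 | intermediate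
36 | 6-methacrylate (2-O-TBS, 13-O-TBDPS) | C=C(C)C(=O)O[C@@H]1C[C@@](C)(O)C[C@H](O[Si](C)(C)C(C)(C)C)/C=C(C)/C=C2/OC(=O)C(CO[Si](c3ccccc3)(c4ccccc4)C(C)(C)C)=C21 | intermediate
37 | C2 alcohol (6-methacrylate, 13-O-TBDPS) | C=C(C)C(=O)O[C@@H]1C[C@@](C)(O)C[C@H](O)/C=C(C)/C=C2/OC(=O)C(CO[Si](c3ccccc3)(c4ccccc4)C(C)(C)C)=C21 | intermediate
38 | 2-acetate 6-methacrylate 13-O-TBDPS ether | C=C(C)C(=O)O[C@@H]1C[C@@](C)(O)C[C@H](OC(C)=O)/C=C(C)/C=C2/OC(=O)C(CO[Si](c3ccccc3)(c4ccccc4)C(C)(C)C)=C21 | intermediate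
39 | (2S,4S,6R)-2-acetoxy-4,13-dihydroxy-6-methacryloyloxygermacra-1(10)E,7(11),8-trien-12,8-olide | C=C(C)C(=O)O[C@@H]1C[C@@](C)(O)C[C@H](OC(C)=O)/C=C(C)/C=C2/OC(=O)C(CO)=C21 | target

**Step count**

Total: 24 steps. Longest linear sequence: 22 steps (4 → 39 through steps 2–10 and 12–24).

**Steps most likely to fail**

1. Step 19 (proposed new method). The ten-membered ring closure may be outrun by intermolecular aldol oligomerisation, by conjugate addition at C1 (eight-membered ring) or by ionisation of the C6 silyloxy group in the silyloxyfuran. Fallback with known chemistry, from 27 back to 34, is an olefination ring closure. Soft enolisation of 27 (t-BuMe2SiOTf, Et3N) and bromination with N-bromosuccinimide would give the γ-bromobutenolide F1. Michaelis–Arbuzov reaction with P(OMe)3 would give the γ-(dimethoxyphosphoryl)butenolide F2. DDQ would then give the C1 alcohol F3, Dess–Martin oxidation the aldehyde F4 and Wittig reaction with 30 the enal phosphonate F5. Intramolecular Horner–Wadsworth–Emmons olefination (LiCl, DBU, MeCN, high dilution) would close the ring irreversibly to 34, where step 20 follows.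

2. Step 6. Oxygen delivery may show poor or reversed facial selectivity, because the homoallylic stereocentre is remote and the two alkene substituents are alike. Fallback, from 12 back to 14, is a stereoconvergent inversion at C4. The C4-epimeric oxirane F6, formed beside or instead of 13, would be converted with Boc2O/DMAP into the tert-butyl carbonate F7. With BF3·OEt2 (CH2Cl2, −40 °C) the carbonate carbonyl oxygen should open the oxirane at the tertiary carbon with inversion, giving the six-membered cyclic carbonate F8 with the C4 oxygen anti to O6 and a free CH2OH. Tosylation (TsCl, pyridine) would give F9. LiAlH4 would then cleave the carbonate and, through the C4 alkoxide, turn the tosylate into oxirane 13 and on into 14.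

3. Step 15. Transmetalation of the sp3 stannane to the hindered tetrasubstituted vinylpalladium species may be too slow, so that triflate hydrolysis or butyl transfer takes over. Fallback, from 24 back to 27, brings in C8 as carbon monoxide. Carbonylative reduction (CO 1 atm, Pd(PPh3)4, Bu3SnH, THF, 50 °C) would give the (Z)-formyl enoate F10. Luche reduction (NaBH4, CeCl3·7H2O, MeOH, −40 °C) would give hydroxymethyl enoate 26, which lactonises to 27.

**Further compounds**

F1 | step 19 | γ-bromobutenolide (C8–Br; 1-O-PMB) | CC[Si](CC)(CC)O[C@@H](C1=C(CO[Si](c2ccccc2)(c3ccccc3)C(C)(C)C)C(=O)OC1Br)C[C@@](C)(O[Si](CC)(CC)CC)C[C@H](O[Si](C)(C)C(C)(C)C)COCc4ccc(OC)cc4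
F2 | step 19 | γ-(dimethoxyphosphoryl)butenolide (1-O-PMB) | CC[Si](CC)(CC)O[C@@H](C1=C(CO[Si](c2ccccc2)(c3ccccc3)C(C)(C)C)C(=O)OC1P(=O)(OC)OC)C[C@@](C)(O[Si](CC)(CC)CC)C[C@H](O[Si](C)(C)C(C)(C)C)COCc4ccc(OC)cc4
F3 | step 19 | C1 alcohol of the phosphonate | CC[Si](CC)(CC)O[C@@H](C1=C(CO[Si](c2ccccc2)(c3ccccc3)C(C)(C)C)C(=O)OC1P(=O)(OC)OC)C[C@@](C)(O[Si](CC)(CC)CC)C[C@H](O[Si](C)(C)C(C)(C)C)CO
F4 | step 19 | C1 aldehyde of the phosphonate | CC[Si](CC)(CC)O[C@@H](C1=C(CO[Si](c2ccccc2)(c3ccccc3)C(C)(C)C)C(=O)OC1P(=O)(OC)OC)C[C@@](C)(O[Si](CC)(CC)CC)C[C@H](O[Si](C)(C)C(C)(C)C)C=O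
F5 | step 19 | (E)-enal phosphonate | CC[Si](CC)(CC)O[C@@H](C1=C(CO[Si](c2ccccc2)(c3ccccc3)C(C)(C)C)C(=O)OC1P(=O)(OC)OC)C[C@@](C)(O[Si](CC)(CC)CC)C[C@H](O[Si](C)(C)C(C)(C)C)/C=C(C)/C=O
F6 | step 6 | C4-epimeric spiro-oxirane (oxirane oxygen syn to O2 and O6) | O[C@@H](COCc1ccccc1)C[C@]2(OC2)C[C@H](O[Si](C)(C)C(C)(C)C)COCc3ccc(OC)cc3
F7 | step 6 | 6-O-tert-butyl carbonate of the epimeric oxirane | CC(C)(C)OC(=O)O[C@@H](COCc1ccccc1)C[C@]2(OC2)C[C@H](O[Si](C)(C)C(C)(C)C)COCc3ccc(OC)cc3
F8 | step 6 | 4,6-cyclic carbonate with C4–CH2OH (C4 inverted) | O=C1O[C@@H](COCc2ccccc2)C[C@@](CO)(O1)C[C@H](O[Si](C)(C)C(C)(C)C)COCc3ccc(OC)cc3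
F9 | step 6 | primary tosylate of the cyclic carbonate | O=C1O[C@@H](COCc2ccccc2)C[C@@](COS(=O)(=O)c4ccc(C)cc4)(O1)C[C@H](O[Si](C)(C)C(C)(C)C)COCc3ccc(OC)cc3
F10 | step 15 | (Z)-formyl enoate (C8 aldehyde cis to the ester) | CC[Si](CC)(CC)O[C@@H](/C(C=O)=C(\CO[Si](c1ccccc1)(c2ccccc2)C(C)(C)C)C(=O)OCC)C[C@@](C)(O[Si](CC)(CC)CC)C[C@H](O[Si](C)(C)C(C)(C)C)COCc3ccc(OC)cc3
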